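**Retrosynthetic overview**

1. Ring A is cut at C4a–C5 and C8–C8a (retro-Diels–Alder), giving the (S)-dihydropyranone sulfoxide 9 and the prenylated 1-methoxy-3-siloxy diene 14.
2. The route rests on the C4a=C8a bond shared by rings A and C. Seen in ring C alone, it is the O1–C8a=C4a–C4=O enone alkene of a 2-aryl-2,3-dihydro-4H-pyran-4-one, so ring A, O7 and the C8 prenyl group can be grown on a ring C that already carries C2.
3. Ring order: the chromene of the B-ring unit is bought in 1; ring C comes from a catalytic asymmetric hetero-Diels–Alder reaction, which sets C2; ring A is closed last.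
4. C4a is activated by a phenylsulfinyl group (iodination, C–S coupling, S-oxidation). Methanol is removed from the cycloadduct before the sulfoxide is eliminated, so that only H8a is left for the syn-elimination; the silyl group is lost in the same flask and step 8 ends at the free phenol.
5. Diene 14 comes from 4-methoxybut-3-en-2-one by α'-prenylation and O-silylation.

Key step: step 8

Assumption: the (S)-BINOL–titanium catalyst is taken to direct the diene to the Si face of the aryl aldehyde, as this catalyst family does in allyl and silyl enolate additions to aromatic aldehydes; if the sense proves opposite, (R)-BINOL is used in the same way.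

**Route**

Step 1
Reactants: 1 6-bromo-2,2-dimethyl-2H-chromene
Product: 3 2,2-dimethyl-2H-chromene-6-carbaldehyde, via aryllithium 2 (not isolated)
Conditions: n-BuLi, THF, −78 °C; DMF, −78 to 0 °C; H2O
Reagents that add atoms: N,N-dimethylformamide, CN(C)C=O
Why: Bromine–lithium exchange on the aryl bromide is fast at −78 °C and the aryllithium is formylated by DMF (Bouveault formylation), conditions to which the chromene alkene and its gem-dimethyl ether are inert.

Step 2
Reactants: 3 2,2-dimethyl-2H-chromene-6-carbaldehyde; 4 Danishefsky's diene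
Product: 6 (S)-2-(2,2-dimethyl-2H-chromen-6-yl)-2,3-dihydro-4H-pyran-4-one, via silyl aldol adduct 5 (not isolated)
Conditions: (S)-BINOL (20 mol%), Ti(Oi-Pr)4 (10 mol%), 4 Å MS, Et2O, −20 °C; then TFA, CH2Cl2, 0 °C
Reagents that add atoms: none
Why: This is a catalytic asymmetric hetero-Diels–Alder reaction in its Mukaiyama aldol/cyclization form, in which the BINOL–titanium complex binds the aldehyde and leaves its Si face open to the diene terminus, setting C2 as (S), and brief TFA treatment then closes ring C by oxa-Michael addition with loss of methanol.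

Step 3
Reactants: 6 (S)-2-(2,2-dimethyl-2H-chromen-6-yl)-2,3-dihydro-4H-pyran-4-one
Product: 7 (S)-2-(2,2-dimethyl-2H-chromen-6-yl)-5-iodo-2,3-dihydro-4H-pyran-4-one
Conditions: I2, pyridine, DMAP (cat.), CH2Cl2, 0 °C to rt
Reagents that add atoms: iodine, II
Why: α-Iodination of the enone (Johnson iodination) should occur at C5, the nucleophilic α-carbon of the vinylogous ester, while the amine-buffered medium leaves the chromene alkene and C2 untouched.

Step 4
Reactants: 7 (S)-2-(2,2-dimethyl-2H-chromen-6-yl)-5-iodo-2,3-dihydro-4H-pyran-4-one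
Product: 8 (S)-2-(2,2-dimethyl-2H-chromen-6-yl)-5-(phenylthio)-2,3-dihydro-4H-pyran-4-one
Conditions: PhSH, Pd2(dba)3 (2.5 mol%), Xantphos (5 mol%), i-Pr2NEt, 1,4-dioxane, 60 °C
Reagents that add atoms: thiophenol, Sc1ccccc1
Why: Palladium-catalysed C–S cross-coupling (Migita-type thiolation) replaces the vinylic iodide under a weak amine base, since a direct addition–elimination with thiolate cannot deliver sulfur to the α-carbon and strong base could open the pyranone by β-elimination at C2.

Step 5
Reactants: 8 (S)-2-(2,2-dimethyl-2H-chromen-6-yl)-5-(phenylthio)-2,3-dihydro-4H-pyran-4-one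
Product: 9 (2S)-2-(2,2-dimethyl-2H-chromen-6-yl)-5-(phenylsulfinyl)-2,3-dihydro-4H-pyran-4-one (both sulfur epimers)
Conditions: mCPBA (1.0 equiv), CH2Cl2, −78 °C
Reagents that add atoms: mCPBA, O=C(OO)c1cccc(Cl)c1
Why: Sulfide-to-sulfoxide oxidation with one equivalent of peracid at −78 °C should be much faster than epoxidation of the chromene alkene, and the uncontrolled sulfur stereocentre is of no consequence because sulfur is expelled in step 8.

Step 6
Reactants: 10 (E)-4-methoxybut-3-en-2-one; 11 prenyl bromide
Product: 13 (E)-1-methoxy-7-methylocta-1,6-dien-3-one, via lithium enolate 12 (not isolated)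
Conditions: LiHMDS, THF, −78 °C; 11, DMPU, −78 to −20 °C
Reagents that add atoms: none
Why: The methyl group is the only enolizable position of the vinylogous ester, so kinetic deprotonation and SN2 alkylation of the lithium enolate with the allylic bromide (enolate alkylation) should give the α'-prenylated ketone.

Step 7
Reactants: 13 (E)-1-methoxy-7-methylocta-1,6-dien-3-one
Product: 14 (1E,3Z)-1-methoxy-7-methyl-3-(trimethylsilyloxy)octa-1,3,6-triene
Conditions: TMSOTf, Et3N, Et2O, 0 °C
Reagents that add atoms: trimethylsilyl trifluoromethanesulfonate, C[Si](C)(C)OS(=O)(=O)C(F)(F)F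
Why: Soft enolization and O-silylation with silyl triflate and amine should give the favoured (Z)-silyl enol ether, which places the prenyl-bearing CH2 on the outside of the s-cis diene as the cycloaddition requires.

Step 8
Reactants: 9 (2S)-2-(2,2-dimethyl-2H-chromen-6-yl)-5-(phenylsulfinyl)-2,3-dihydro-4H-pyran-4-one; 14 (1E,3Z)-1-methoxy-7-methyl-3-(trimethylsilyloxy)octa-1,3,6-triene
Product: 18 (2S)-7-hydroxy-2-(2,2-dimethyl-2H-chromen-6-yl)-8-(3-methylbut-2-en-1-yl)-2,3-dihydro-4H-chromen-4-one (target), via cycloadduct 15 (not isolated), via sulfinyl enone 16 (not isolated), via cyclohexadienone 17 (not isolated)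
Conditions: 14 (2 equiv), Eu(fod)3 (5 mol%), toluene, 0 °C; TFA (10 mol%), 0 °C; pyridine (20 mol%), 60 °C
Reagents that add atoms: none
Why: The electron-rich 1-methoxy-3-siloxy diene adds in a normal-electron-demand [4+2] cycloaddition across the C4a=C8a alkene of 9, which the C4 ketone and the sulfinyl group (both bound by the europium Lewis acid) activate, so ring A is closed in one intermolecular cycloaddition that forms C8–C8a and C4a–C5; a stepwise Michael addition and ring closure under the Lewis acid would lead to the same adduct 15. The closest known reaction type is the Diels–Alder and elimination benzannulation of Danishefsky-type dienes with α-sulfinyl enones, sulfinylquinones and 3-acceptor-substituted chromones. The step needs regioselectivity only: the prenyl-bearing diene terminus carries the largest HOMO coefficient and C8a, which is β to both the ketone and the sulfinyl group, the largest LUMO coefficient, so O7 ends up para to C4a and the prenyl group on C8. Catalytic acid then ionizes the allylic methyl ether with the help of the silyl enol ether and gives enone 16, the silyl group leaving as methoxytrimethylsilane; because this is done before any heating, C5 is already sp2 and the thermal syn-elimination of benzenesulfenic acid can only take H8a, which is cis to sulfur since the cycloaddition is suprafacial, and dienone 17 tautomerizes to the phenol. No new stereocentre survives, because every sp3 centre created in 15 is erased on aromatization, so endo/exo and facial selectivity are irrelevant; C2 lies outside the reacting π system, and strong base is avoided because 16 and the flavanone could open by β-elimination of O1.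

**Compound list**

1 | 6-bromo-2,2-dimethyl-2H-chromene | CC1(C)C=Cc2cc(Br)ccc2O1 | starting material
2 | (2,2-dimethyl-2H-chromen-6-yl)lithium | [Li]c1ccc2c(c1)C=CC(C)(C)O2 | intermediate (not isolated)
3 | 2,2-dimethyl-2H-chromene-6-carbaldehyde | CC1(C)C=Cc2cc(C=O)ccc2O1 | intermediate
4 | Danishefsky's diene, (E)-1-methoxy-3-(trimethylsilyloxy)buta-1,3-diene | CO/C=C/C(=C)O[Si](C)(C)C | starting material
5 | (S,E)-5-(2,2-dimethyl-2H-chromen-6-yl)-1-methoxy-5-(trimethylsilyloxy)pent-1-en-3-one | CO/C=C/C(=O)C[C@@H](c1ccc2c(c1)C=CC(C)(C)O2)O[Si](C)(C)C | intermediate (not isolated)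
6 | (S)-2-(2,2-dimethyl-2H-chromen-6-yl)-2,3-dihydro-4H-pyran-4-one | O=C1C[C@@H](c2ccc3c(c2)C=CC(C)(C)O3)OC=C1 | intermediate
7 | (S)-2-(2,2-dimethyl-2H-chromen-6-yl)-5-iodo-2,3-dihydro-4H-pyran-4-one | O=C1C[C@@H](c2ccc3c(c2)C=CC(C)(C)O3)OC=C1I | intermediate
8 | (S)-2-(2,2-dimethyl-2H-chromen-6-yl)-5-(phenylthio)-2,3-dihydro-4H-pyran-4-one | O=C1C[C@@H](c2ccc3c(c2)C=CC(C)(C)O3)OC=C1Sc1ccccc1 | intermediate
9 | (2S)-2-(2,2-dimethyl-2H-chromen-6-yl)-5-(phenylsulfinyl)-2,3-dihydro-4H-pyran-4-one, both sulfur epimers | O=C1C[C@@H](c2ccc3c(c2)C=CC(C)(C)O3)OC=C1S(=O)c1ccccc1 | intermediate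
10 | (E)-4-methoxybut-3-en-2-one | CO/C=C/C(C)=O | starting material
11 | prenyl bromide, 1-bromo-3-methylbut-2-ene | CC(C)=CCBr | starting material
12 | lithium enolate of 10, lithium (E)-4-methoxybuta-1,3-dien-2-olate | CO/C=C/C(=C)O[Li] | intermediate (not isolated)
13 | (E)-1-methoxy-7-methylocta-1,6-dien-3-one | CO/C=C/C(=O)CCC=C(C)C | intermediate
14 | (1E,3Z)-1-methoxy-7-methyl-3-(trimethylsilyloxy)octa-1,3,6-triene | CO/C=C/C(O[Si](C)(C)C)=C/CC=C(C)C | intermediate
15 | (2S)-2-(2,2-dimethyl-2H-chromen-6-yl)-5-methoxy-8-(3-methylbut-2-en-1-yl)-4a-(phenylsulfinyl)-7-(trimethylsilyloxy)-2,3,4a,5,8,8a-hexahydro-4H-chromen-4-one, cis-fused, diastereomer mixture | CC(C)=CCC1C(O[Si](C)(C)C)=CC(OC)C2(S(=O)c3ccccc3)C(=O)C[C@@H](c3ccc4c(c3)C=CC(C)(C)O4)OC12 | intermediate (not isolated)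
16 | (2S)-2-(2,2-dimethyl-2H-chromen-6-yl)-8-(3-methylbut-2-en-1-yl)-4a-(phenylsulfinyl)-2,3,8,8a-tetrahydro-4H-chromene-4,7(4aH)-dione, diastereomer mixture | CC(C)=CCC1C(=O)C=CC2(S(=O)c3ccccc3)C(=O)C[C@@H](c3ccc4c(c3)C=CC(C)(C)O4)OC12 | intermediate (not isolated)
17 | (2S)-2-(2,2-dimethyl-2H-chromen-6-yl)-8-(3-methylbut-2-en-1-yl)-2,3-dihydro-4H-chromene-4,7(8H)-dione | CC(C)=CCC1C(=O)C=CC2=C1O[C@H](c1ccc3c(c1)C=CC(C)(C)O3)CC2=O | intermediate (not isolated)
18 | (2S)-7-hydroxy-2-(2,2-dimethyl-2H-chromen-6-yl)-8-(3-methylbut-2-en-1-yl)-2,3-dihydro-4H-chromen-4-one | CC(C)=CCc1c(O)ccc2c1O[C@H](c1ccc3c(c1)C=CC(C)(C)O3)CC2=O | target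

**Step count**

Total steps: 8. Longest linear sequence: 6 steps (steps 1, 2, 3, 4, 5 and 8); the diene branch (steps 6 and 7) joins at step 8.

**Steps most likely to fail**

Step 8. The cycloaddition may be too slow at the temperature at which the β-keto sulfoxide is still intact. The syn-elimination would then overtake the acid unmasking and could remove H5 instead of H8a, after which ring A can aromatize only by expelling O1, which opens ring C. The Lewis acid could also consume the silyl enol ether before it adds. The fallback sets out from sulfoxide 9 and prenyl bromide 11 and comes back to the route at sulfinyl enone 16. Purchased 4-(dimethylamino)but-3-en-2-one would be deprotonated with KHMDS in THF at −78 °C and alkylated with 11 to give (E)-1-(dimethylamino)-7-methylocta-1,6-dien-3-one F1. A second deprotonation with KHMDS and trapping with TBSCl would give (1E,3Z)-3-(tert-butyldimethylsilyloxy)-N,N,7-trimethylocta-1,3,6-trien-1-amine F2. This 1-amino-3-siloxy diene is far more nucleophilic than 14 and should add to 9 in toluene at or below room temperature without any Lewis acid, giving the amino cycloadduct F3 with the same regiochemistry. Dilute HF in acetonitrile at 0 °C should remove dimethylamine and the silyl group to give 16, which is carried on to 18 by the last stage of step 8 (pyridine, 60 °C).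

Step 2. Facial selectivity may be insufficient or reversed with this electron-rich aldehyde, and the enantiomeric purity may erode through ionization of the p-alkoxybenzylic C2–O bond during the acid ring closure. The fallback sets out from aldehyde 3 and comes back at pyranone 6. An acetate aldol addition of the titanium enolate of N-acetyl-4-benzylthiazolidine-2-thione (TiCl4, i-Pr2NEt, CH2Cl2, −78 °C) would be used, with the auxiliary hand chosen so that the (S)-carbinol is the major diastereomer; it is written here with the (R)-auxiliary. Chromatographic separation would give (S)-1-[(R)-4-benzyl-2-thioxothiazolidin-3-yl]-3-(2,2-dimethyl-2H-chromen-6-yl)-3-hydroxypropan-1-one F4, so the configuration at the future C2 is secured by separation of diastereomers and not by a catalyst. Displacement of the auxiliary with N,O-dimethylhydroxylamine hydrochloride and imidazole would give the Weinreb amide (S)-3-(2,2-dimethyl-2H-chromen-6-yl)-3-hydroxy-N-methoxy-N-methylpropanamide F5. Excess ethynylmagnesium bromide in THF at 0 °C would give the β-hydroxy ynone (S)-5-(2,2-dimethyl-2H-chromen-6-yl)-5-hydroxypent-1-yn-3-one F6. Silver triflate-catalysed 6-endo cyclization of the hydroxyl group onto the ynone in CH2Cl2 would then give 6.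

Step 4. The thiol may add reversibly to the vinylogous ester and poison the catalyst, or the iodide may be lost reductively, so that C–S coupling does not take place. The fallback sets out from pyranone 6 and comes back at sulfide 8, so it also bypasses iodide 7. Conjugate reduction of 6 with L-Selectride in THF at −78 °C and trapping of the resulting enolate with S-phenyl benzenethiosulfonate would give (2S)-2-(2,2-dimethyl-2H-chromen-6-yl)-5-(phenylthio)tetrahydro-4H-pyran-4-one F7 as a mixture of C5 epimers. N-Chlorosuccinimide in CH2Cl2 at 0 °C would chlorinate the sulfur-bearing carbon to give (2S)-5-chloro-2-(2,2-dimethyl-2H-chromen-6-yl)-5-(phenylthio)tetrahydro-4H-pyran-4-one F8. Loss of hydrogen chloride toward C6 on treatment with triethylamine would then give 8.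

**Further compounds**

F1 | step 8 | (E)-1-(dimethylamino)-7-methylocta-1,6-dien-3-one | CN(C)/C=C/C(=O)CCC=C(C)C
F2 | step 8 | (1E,3Z)-3-(tert-butyldimethylsilyloxy)-N,N,7-trimethylocta-1,3,6-trien-1-amine | CN(C)/C=C/C(O[Si](C)(C)C(C)(C)C)=C/CC=C(C)C
F3 | step 8 | (2S)-7-(tert-butyldimethylsilyloxy)-5-(dimethylamino)-2-(2,2-dimethyl-2H-chromen-6-yl)-8-(3-methylbut-2-en-1-yl)-4a-(phenylsulfinyl)-2,3,4a,5,8,8a-hexahydro-4H-chromen-4-one | CC(C)=CCC1C(O[Si](C)(C)C(C)(C)C)=CC(N(C)C)C2(S(=O)c3ccccc3)C(=O)C[C@@H](c3ccc4c(c3)C=CC(C)(C)O4)OC12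
F4 | step 2 | (S)-1-[(R)-4-benzyl-2-thioxothiazolidin-3-yl]-3-(2,2-dimethyl-2H-chromen-6-yl)-3-hydroxypropan-1-one | O=C(C[C@H](O)c1ccc2c(c1)C=CC(C)(C)O2)N1C(=S)SC[C@H]1Cc1ccccc1
F5 | step 2 | (S)-3-(2,2-dimethyl-2H-chromen-6-yl)-3-hydroxy-N-methoxy-N-methylpropanamide | CON(C)C(=O)C[C@H](O)c1ccc2c(c1)C=CC(C)(C)O2
F6 | step 2 | (S)-5-(2,2-dimethyl-2H-chromen-6-yl)-5-hydroxypent-1-yn-3-one | C#CC(=O)C[C@H](O)c1ccc2c(c1)C=CC(C)(C)O2
F7 | step 4 | (2S)-2-(2,2-dimethyl-2H-chromen-6-yl)-5-(phenylthio)tetrahydro-4H-pyran-4-one | O=C1C[C@@H](c2ccc3c(c2)C=CC(C)(C)O3)OCC1Sc1ccccc1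
F8 | step 4 | (2S)-5-chloro-2-(2,2-dimethyl-2H-chromen-6-yl)-5-(phenylthio)tetrahydro-4H-pyran-4-one | O=C1C[C@@H](c2ccc3c(c2)C=CC(C)(C)O3)OCC1(Cl)Sc1ccccc1
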